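## Structural features

The target is an open chain of ten benzene rings (A to J) joined only by nine diaryl ether oxygens. It carries twenty-six free phenolic hydroxyls, has no carbon–carbon bond between rings and no stereocenter, so no stereochemical relationship has to be set. Ring A is a 2,4,6-trihydroxyphenyl end and ring J a 3,4,5-trihydroxyphenyl end. Rings B, D, F and H are 1,4-dioxygenated with hydroxyls on C3 and C5, and rings C, E, G and I take the incoming ether oxygen on C1, pass the chain on through the oxygen on C2, and carry hydroxyls on C3, C4, C5 and the only hydrogen on C6. The chain is therefore ring A, four identical two-ring repeats (B–C, D–E, F–G, H–I) and ring J. Five ether bonds (A–B, C–D, E–F, G–H, I–J) run from an oxygen flanked by two oxygenated carbons to an aryl carbon with two free ortho positions. The four bonds inside the repeats link such a flanked oxygen to a carbon that itself stands ortho to an aryloxy group, and these are the real difficulty because both partners are electron-rich and ortho-substituted. The free polyphenol, with pyrogallol- and hydroxyquinol-type rings, is very easily oxidised in air, so all hydroxyls travel as methyl ethers to the last step; the other fragile species are the aryl ethynyl ether and the chromium carbene complex. The key step exploits ring I, which has oxygen on C1–C5 and hydrogen on C6: C1 and C6 come from an ethynyl ether on O4 of ring H, C5 from a methoxycarbene carbon, C4 and C3 from a 1,2-dimethoxyvinyl group and C2 from a carbonyl ligand, so the hindered H–I ether bond exists before the ring does and the one hydroxyl born free (on C2) is the one that must carry ring J.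

## Logic of the disconnections

34 ⇒ 33. All twenty-six hydroxyls are masked as methyl ethers, so the bonds broken in the forward direction are the O–CH3 bonds. The reason is the air sensitivity of 34 and the need for ethers that survive organolithium, copper, iridium and chromium chemistry. The gain is an oxidation-stable, chromatographable intermediate. The demand is one reagent that cleaves every alkyl–oxygen bond and none of the nine aryl–O–aryl bonds, with isolation of 34 under exclusion of air.

33 ⇒ 32 + 2. The bond from the oxygen on C2 of ring I to C1 of ring J is cut. Ring J has no ortho substituent and 32 has a single free hydroxyl, so no selectivity question arises. The gain is the removal of a whole ring with a purchasable reagent. The demand is a copper-mediated arylation that tolerates a phenol flanked by an aryloxy and a methoxy group.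

32 ⇒ 24 + 30. Ring I is opened at C5–C6, C1–C2 and C2–C3. The cut is made here because it turns the hardest ether bond of the last repeat into the O–C(sp) bond of 24 and delivers all five oxygens of ring I in place, with only the C2 hydroxyl free. The gain is one ring, three skeletal bonds and a built-in differentiation of C2. The demand is an alkyne insertion of defined orientation, a carbonyl insertion that follows it, and a demetalation that does not oxidise the 4-methoxyphenol.

30 ⇒ 26 + 27, and 26 ⇒ 25. The carbene carbon–vinyl bond and the O–CH3 bond of the carbene are cut; the carbene carbon is a carbonyl ligand of 27. The alkene of 26 is traced to loss of methanol from 25. The gain is a three-component assembly from bulk chemicals. The demand is a vinyl anion that keeps its geometry and does not eliminate methoxide before it is trapped.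

24 ⇒ 21. The triple bond is traced to a 1,2-dichlorovinyl ether by retro-loss of two chlorines. 24 is too labile to carry through several steps, whereas 21 tolerates copper, base and chromatography. The demand is a strong base at low temperature that does not metalate the methoxylated rings.

21 ⇒ 16 + 20, and 20 ⇒ 19 ⇒ 17 + 18. The bond from the oxygen on C2 of ring G to C1 of ring H is cut, an ether bond of the unhindered kind. Ring H arrives with the masked alkyne already on O4, so no protecting group on that oxygen and no free octamer phenol is needed. 20 comes from 19 by release of the boronic acid, and 19 from 17 and 18 by O-vinylation. The demand is that the dichlorovinyl ether survive periodate and the copper coupling.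

16 ⇒ 15 ⇒ 14 + 9, 14 ⇒ 13 ⇒ 12 + 9, 12 ⇒ 11 ⇒ 10 + 9. Three identical cuts are made at the bonds from a flanked oxygen to C1 of rings F, D and B, each paired with removal of a methoxymethyl group. The repeat of the target lets one building block, 9, serve three times. The gain is that seven rings reduce to one purchasable phenol and one two-ring boronic acid. The demand is that each coupling work on a progressively larger hindered phenol.

9 ⇒ 7 ⇒ 6. The C–B bond on C1 of ring B is cut, then the O–CH2 bond of the acetal. C1–H of ring B is the only aromatic C–H of 7 without an ortho substituent, so a sterically controlled C–H borylation can install boron without a halogen having been carried. The demand is a protecting group that has no reactive C–H bond and that comes off in acid.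

6 ⇒ 3 ⇒ 1 + 2. The C2–O bond of ring C is cut first, then the ether bond between rings B and C. Removing the ortho oxygen of ring C makes that ring symmetrical and free of ortho substituents, so the hindered B–C bond becomes an ordinary arylation of 1 by 2. The demand is a metalation that selects the one C–H lying between two oxygens.

## Other disconnections considered

Alternative 1: The cut removes both aryl–oxygen bonds of ring H at once, the bond from the oxygen on C2 of ring G to C1 of ring H and the bond from C4 of ring H to the oxygen on C1 of ring I. In the forward sense the cationic complex A1, in which 2,5-dichloro-1,3-dimethoxybenzene is bound eta-6 to a CpRu+ unit, would undergo two nucleophilic aromatic substitutions. The phenoxide of 16 would attack the open C5–Cl first, then the phenoxide of the ring I–J phenol A2 would attack the C2–Cl between the two methoxy groups, giving the ruthenium-bound permethyl decamer A3. Photolysis in acetonitrile would release the arene before demethylation.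
- In its favour: the union is convergent (seven, one and two rings); activation by the metal lets a weak base and mild temperature form ether bonds to an electron-rich ring; 16 is already a compound of the chosen route; no labile alkyne or carbene complex is needed.
- Against it here: the second substitution must take place at a carbon flanked by two methoxy groups, on a ring made more electron-rich by the first aryloxy group. The order of the two substitutions rests on sterics alone. A bifunctional electrophile may take up two molecules of 16. Ruthenium is stoichiometric, the cationic intermediate of high mass is awkward to purify, and decomplexation is an extra step.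
- Comparison: on structure, both plans avoid coupling two hindered partners, one by activating ring H, the other by building ring I. On mechanism, stepwise addition–elimination on a metal-bound arene is more predictable than an insertion cascade, which is a point for the alternative. On convergence the alternative is better. On step count the two should be about equal, since A2 needs some three to four steps of its own and the union, decomplexation and demethylation add four more to the ten that lead to 16. The chosen plan is kept because its ring closure sets the five oxygens and the free C2 hydroxyl with no competing site.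

Alternative 2: The cut opens ring A at C2–C3 and C5–C6. In the forward sense the nonamer aryloxymalonate A5, whose malonate carbon is the future C1, would be condensed under alkoxide with dimethyl 3-oxopentanedioate A4. Each methylene of A4 would be acylated by one ester of A5, and enolisation would give ring A as the trihydroxyisophthalate A6. Saponification and double decarboxylation would then clear C3 and C5.
- In its favour: the reagents are cheap and no transition metal is involved. Ring A appears with its three hydroxyls free. The ether oxygen of A5 would come from simple O-alkylation of an unhindered phenol by a halomalonate, so the A–B bond needs no arylation of a hindered oxygen; on that single bond the alternative is the equal of the chosen plan and arguably the gentler.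
- Against it here: ring A is the least demanding ring. The chosen route buys it as 10 and attaches it in one step, whereas the alternative spends an alkylation, a condensation and a hydrolysis–decarboxylation on it. The condensation would be run last, on a nine-ring substrate, against self-condensation of A4 and retro-Claisen cleavage. The nonamer would have to be grown in the opposite sense, which leaves all four hindered bonds unsolved.
- Comparison: the mechanism is classical carbonyl chemistry and is safe in handling, which is better than chromium. Structurally it addresses an easy bond, and in step economy it is worse by two to three steps.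

Alternative 3: The cut opens ring C at C5–C6. In the forward sense the cyclobutenone A7, formed by addition of a lithiated 1-aryloxyvinyl nucleophile to a squaric ester, would be heated. Four-electron ring opening would give a dienylketene, six-electron closure between the ketene carbon and the vinyl CH2 followed by tautomerisation would give the hydroquinone A8.
- In its favour: the rearrangement is thermal and metal-free and uses cheap reagents. Connectivity is fixed by the preceding 1,2-addition, so there is no orientation question like that of an alkyne insertion, which makes it better than the chosen key step on regiochemical certainty. Like the chosen step, it forms the hindered ether bond before the ring and brings every oxygen with the ring; on that point the two are equal.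
- Against it here: A8 has two free hydroxyls, on C2 and C5. The C5 hydroxyl must be methylated and the C2 hydroxyl kept for arylation, a selective step that the carbene route avoids because C5 arrives as its methyl ether. The hydroquinone is prone to air oxidation to the quinone. The lithiation of the aryl vinyl ether must beat ring metalation next to methoxy groups. The step is placed on ring C, so rings E, G and I still need their own solution.
- Comparison: mechanistically the two are close relatives (ketene electrocyclisation). Handling is better without chromium. Step economy for one ring is about equal (vinyl ether, addition, thermolysis, selective methylation against dichlorovinyl ether, alkyne, carbene complex, annulation). The chosen plan wins on differentiation of the two oxygens.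

Key step: step 17

Assumption: 10 and 17 are treated as purchasable, and the vinyllithium 28, whose C–Li bond is anti to the β-methoxy group, is taken to persist at −78 °C long enough to be trapped, as the ring-constrained 5,6-dihydro-1,4-dioxin-2-yllithium with the same anti arrangement does.

Remark on regiochemistry: in an aryl ethynyl ether the terminal CH carbon is the nucleophilic one, so its bonding to the electrophilic carbene carbon is favoured electronically as well as sterically; the polarisation of the ynol ether supports the required orientation and does not work against it.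

Convention: "ring A–X oligomer" means the chain of the target from ring A through ring X with every hydroxyl as its methyl ether; the group named sits on the chain-end oxygen (O2 of rings C, E, G, I; O4 of ring H).

## Route

Step 1
Reactants: 1 2,6-dimethoxyphenol; 2 3,4,5-trimethoxyphenylboronic acid
Product: 3 5-(2,6-dimethoxyphenoxy)-1,2,3-trimethoxybenzene
Conditions: Cu(OAc)2, pyridine, 4 Å MS, CH2Cl2, dry air, rt
Reagents that add atoms: none
Why: Chan–Lam oxidative O-arylation of a phenol by an arylboronic acid; the boronic acid has no ortho substituent, so the di-ortho-methoxy phenol is tolerated. Forming the ring B–C ether before ring C has its C2 oxygen turns the hardest bond of the repeat into an ordinary coupling.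

Step 2
Reactants: 3 5-(2,6-dimethoxyphenoxy)-1,2,3-trimethoxybenzene
Product: 6 6-(2,6-dimethoxyphenoxy)-2,3,4-trimethoxyphenol, via ring C aryllithium 4 (not isolated), via dimethyl arylboronate 5 (not isolated)
Conditions: n-BuLi, TMEDA, THF, −20 → 0 °C; B(OMe)3, −78 °C → rt; AcOH, 30% H2O2, 0 °C → rt
Reagents that add atoms: hydrogen peroxide, OO
Why: Directed ortho-metalation, borylation and oxidation in one pot; C2–H of ring C is the only hydrogen of 3 that lies between two oxygens (aryloxy and methoxy), so it should be removed in preference to the ring B hydrogens, which have at most one ortho oxygen. Oxidation of the C–B bond puts the hydroxyl exactly where the metal was.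

Step 3
Reactants: 6 6-(2,6-dimethoxyphenoxy)-2,3,4-trimethoxyphenol
Product: 7 1-(2,6-dimethoxyphenoxy)-3,4,5-trimethoxy-2-(methoxymethoxy)benzene
Conditions: NaH, MOMCl, THF/DMF, 0 °C → rt
Reagents that add atoms: chloromethyl methyl ether, COCCl
Why: Williamson-type O-alkylation of the sodium phenoxide; the small electrophile reaches the flanked oxygen, and the acetal has no aromatic C–H that could interfere in the next step.

Step 4
Reactants: 7 1-(2,6-dimethoxyphenoxy)-3,4,5-trimethoxy-2-(methoxymethoxy)benzene
Product: 9 [3,5-dimethoxy-4-[3,4,5-trimethoxy-2-(methoxymethoxy)phenoxy]phenyl]boronic acid, via pinacol boronate 8 (not isolated)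
Conditions: [Ir(OMe)(cod)]2 (cat.), dtbpy (cat.), B2pin2, THF, 80 °C; then NaIO4, NH4OAc, acetone/H2O, rt
Reagents that add atoms: bis(pinacolato)diboron, CC1(C)OB(OC1(C)C)B1OC(C)(C)C(C)(C)O1; water, O
Why: Iridium-catalysed aromatic C–H borylation is sterically controlled, and C1–H of ring B (para to the ether oxygen) is the only aromatic hydrogen of 7 without an ortho substituent. Periodate cleavage of the pinacol in the same pot frees the boronic acid, the better partner for copper-mediated arylation; the acetal tolerates the buffered conditions.

Step 5
Reactants: 10 2,4,6-trimethoxyphenol; 9 ring B–C boronic acid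
Product: 11 ring A–C trimer methoxymethyl ether
Conditions: Cu(OAc)2, pyridine, 4 Å MS, CH2Cl2, dry air, rt
Reagents that add atoms: none
Why: Chan–Lam O-arylation as in step 1; the boron-bearing carbon of 9 has two free ortho positions, so the hindered, electron-rich phenol 10 should couple. The acetal and the methyl ethers are inert to the copper acetate/pyridine system.

Step 6
Reactants: 11 ring A–C trimer methoxymethyl ether
Product: 12 ring A–C trimer phenol (free OH on C2 of ring C)
Conditions: HCl (cat.), MeOH/THF, 45 °C
Reagents that add atoms: none
Why: Acid-catalysed methanolysis of a methoxymethyl acetal; aryl methyl ethers and diaryl ethers are stable to dilute HCl in methanol.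

Step 7
Reactants: 12 ring A–C trimer phenol; 9 ring B–C boronic acid
Product: 13 ring A–E pentamer methoxymethyl ether
Conditions: Cu(OAc)2, pyridine, 4 Å MS, CH2Cl2, dry air, rt
Reagents that add atoms: none
Why: Chan–Lam O-arylation; the phenol of 12 has the same local environment (between an aryloxy and a methoxy group) as in every later iteration, and 9 is used in excess to offset protodeboronation.

Step 8
Reactants: 13 ring A–E pentamer methoxymethyl ether
Product: 14 ring A–E pentamer phenol (free OH on C2 of ring E)
Conditions: HCl (cat.), MeOH/THF, 45 °C
Reagents that add atoms: none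
Why: Acid-catalysed acetal methanolysis as in step 6; nothing else in 13 is acid-labile.

Step 9
Reactants: 14 ring A–E pentamer phenol; 9 ring B–C boronic acid
Product: 15 ring A–G heptamer methoxymethyl ether
Conditions: Cu(OAc)2, pyridine, 4 Å MS, CH2Cl2, dry air, rt
Reagents that add atoms: none
Why: Third Chan–Lam O-arylation with the same building block; the reacting centres are identical to those of step 7 and chain length should have little influence at room temperature in CH2Cl2.

Step 10
Reactants: 15 ring A–G heptamer methoxymethyl ether
Product: 16 ring A–G heptamer phenol (free OH on C2 of ring G)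
Conditions: HCl (cat.), MeOH/THF, 45 °C
Reagents that add atoms: none
Why: Acid-catalysed acetal methanolysis as in steps 6 and 8.

Step 11
Reactants: 17 4-hydroxy-3,5-dimethoxyphenylboronic acid pinacol ester; 18 trichloroethylene
Product: 19 4-[(E)-1,2-dichlorovinyloxy]-3,5-dimethoxyphenylboronic acid pinacol ester
Conditions: K2CO3, DMF, 70 °C
Reagents that add atoms: none
Why: Base-mediated O-vinylation: the phenoxide adds to dichloroacetylene formed in situ from 18, and anti addition gives the E alkene (chlorines trans). The dichlorovinyl ether is a robust masked ethynyl ether, and anhydrous carbonate leaves the pinacol boronate intact.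

Step 12
Reactants: 19 4-[(E)-1,2-dichlorovinyloxy]-3,5-dimethoxyphenylboronic acid pinacol ester
Product: 20 [4-[(E)-1,2-dichlorovinyloxy]-3,5-dimethoxyphenyl]boronic acid
Conditions: NaIO4, NH4OAc, acetone/H2O, rt
Reagents that add atoms: water, O
Why: Oxidative cleavage of the pinacol by periodate drives hydrolysis of the boronic ester; the electron-poor dichlorovinyl ether has nothing that periodate attacks.

Step 13
Reactants: 16 ring A–G heptamer phenol; 20 ring H boronic acid
Product: 21 ring A–H octamer (E)-1,2-dichlorovinyl ether
Conditions: Cu(OAc)2, pyridine, 4 Å MS, CH2Cl2, dry air, rt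
Reagents that add atoms: none
Why: Chan–Lam O-arylation of the ring G phenol by an unhindered boronic acid; ring H arrives with the masked alkyne on O4, so no protecting-group step is spent on that oxygen.

Step 14
Reactants: 21 ring A–H octamer (E)-1,2-dichlorovinyl ether
Product: 24 ring A–H octamer aryl ethynyl ether, via octamer chloroethynyl ether 22 (not isolated), via octamer lithium acetylide 23 (not isolated)
Conditions: n-BuLi (2.5 equiv), THF, −78 → −40 °C; MeOH, −78 °C
Reagents that add atoms: none
Why: Dehydrochlorination to the chloroalkyne and chlorine–lithium exchange by a second equivalent of butyllithium give the lithium acetylide, which is protonated cold (the established route from dichlorovinyl ethers to ynol ethers). At −78 °C without a diamine, ring metalation of the methoxyarenes should be too slow to compete; 24 is used at once.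

Step 15
Reactants: 25 1,1,2-trimethoxyethane
Product: 26 (Z)-1,2-dimethoxyethene
Conditions: TMSOTf, i-Pr2NEt, CH2Cl2, 0 °C → rt; fractional distillation
Reagents that add atoms: none
Why: Silyl triflate/amine-mediated elimination of methanol from an acetal (oxocarbenium formation, then deprotonation) gives the enol ether. The Z isomer, the more stable one for vicinal dialkoxyethenes, is collected by fractional distillation.

Step 16
Reactants: 26 (Z)-1,2-dimethoxyethene; 27 chromium hexacarbonyl, Cr(CO)6
Product: 30 pentacarbonyl[(Z)-1,2-dimethoxyvinyl(methoxy)carbene]chromium, via (Z)-1,2-dimethoxyvinyllithium 28 (not isolated), via lithium acylchromate 29 (not isolated)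
Conditions: t-BuLi, THF, −78 °C; 27, Et2O, −78 → 0 °C; Me3OBF4, CH2Cl2, 0 °C
Reagents that add atoms: trimethyloxonium tetrafluoroborate, C[O+](C)C.F[B-](F)(F)F
Why: Fischer synthesis of an alkoxycarbene complex: vinylic deprotonation alpha to oxygen with retention of the alkene geometry, addition of the vinyllithium to a carbonyl ligand of Cr(CO)6, and O-methylation of the acylchromate by the oxonium salt. The vinyllithium is kept at −78 °C and transferred at once to limit loss of LiOMe.

Step 17
Reactants: 24 ring A–H octamer aryl ethynyl ether; 30 pentacarbonyl[(Z)-1,2-dimethoxyvinyl(methoxy)carbene]chromium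
Product: 32 ring A–I nonamer phenol (free OH on C2 of ring I), via tricarbonylchromium arene complex 31 (not isolated)
Conditions: THF, 50 °C, Ar; then air, daylight, Et2O, rt
Reagents that add atoms: none
Why: Dötz benzannulation of an alkenyl(alkoxy)carbene complex of Cr(CO)5 with a terminal alkyne, a reaction type that is known for aryl ethynyl ethers. Thermal loss of one CO from 30 opens a site for 24, and the alkyne inserts into the chromium–carbene bond so that its CH carbon (C6) bonds to the carbene carbon (C5) while its aryloxy-bearing carbon (C1) stays on chromium. Migratory insertion of a carbonyl ligand at that carbon forms the C1–C2 bond and gives an eta-4 vinylketene complex. Ring I then closes by six-electron electrocyclisation between the ketene carbon C2 and the vinyl β-carbon C3, and tautomerisation of the cyclohexadienone gives the phenol, held at first as its Cr(CO)3 complex 31 and released by mild air oxidation. No stereocenter is formed; the Z geometry of the vinyl group is lost on aromatisation and serves only to put the β-hydrogen, not the β-methoxy group, on the inner side of the closing triene. The selectivity needed is the orientation of insertion: the small terminal hydrogen next to the carbene carbon is the normal steric outcome, and the nucleophilic CH carbon of the ynol ether meeting the electrophilic carbene carbon points the same way. Because the new C2 hydroxyl is para to the C5 methoxy group, strong oxidants such as cerium salts are avoided in the work-up.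

Step 18
Reactants: 32 ring A–I nonamer phenol; 2 3,4,5-trimethoxyphenylboronic acid
Product: 33 permethylated ring A–J decamer
Conditions: Cu(OAc)2, pyridine, 4 Å MS, CH2Cl2, dry air, rt
Reagents that add atoms: none
Why: Chan–Lam O-arylation of the only free hydroxyl by an unhindered, electron-rich boronic acid used in excess; the reacting phenol has the same surroundings as those of steps 7, 9 and 13.

Step 19
Reactants: 33 permethylated ring A–J decamer
Product: 34 the target, CNP0255890.0 (all twenty-six oxygens as free hydroxyls)
Conditions: BBr3 (large excess), CH2Cl2, −78 °C → rt, Ar; MeOH, 0 °C; degassed H2O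
Reagents that add atoms: none
Why: Lewis acid cleavage of aryl methyl ethers by BBr3 (complexation at oxygen, bromide attack at methyl). Diaryl ether bonds offer no alkyl carbon to bromide and should stay intact. A large excess and exclusion of air are needed for twenty-six ethers and an oxidation-prone product.

## Compound list

1 | 2,6-dimethoxyphenol | COc1cccc(OC)c1O | starting material
2 | 3,4,5-trimethoxyphenylboronic acid | COc1cc(B(O)O)cc(OC)c1OC | starting material
3 | 5-(2,6-dimethoxyphenoxy)-1,2,3-trimethoxybenzene | COc1cccc(OC)c1Oc1cc(OC)c(OC)c(OC)c1 | intermediate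
4 | ring C aryllithium of 3 (lithium on C2 of ring C) | COc1cccc(OC)c1Oc1cc(OC)c(OC)c(OC)c1[Li] | intermediate (not isolated)
5 | dimethyl [6-(2,6-dimethoxyphenoxy)-2,3,4-trimethoxyphenyl]boronate | COc1cccc(OC)c1Oc1cc(OC)c(OC)c(OC)c1B(OC)OC | intermediate (not isolated)
6 | 6-(2,6-dimethoxyphenoxy)-2,3,4-trimethoxyphenol | COc1cccc(OC)c1Oc1cc(OC)c(OC)c(OC)c1O | intermediate
7 | 1-(2,6-dimethoxyphenoxy)-3,4,5-trimethoxy-2-(methoxymethoxy)benzene | COc1cccc(OC)c1Oc1cc(OC)c(OC)c(OC)c1OCOC | intermediate
8 | pinacol boronate of 7 (boron on C1 of ring B) | COc1cc(B2OC(C)(C)C(C)(C)O2)cc(OC)c1Oc1cc(OC)c(OC)c(OC)c1OCOC | intermediate (not isolated)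
9 | [3,5-dimethoxy-4-[3,4,5-trimethoxy-2-(methoxymethoxy)phenoxy]phenyl]boronic acid | COc1cc(B(O)O)cc(OC)c1Oc1cc(OC)c(OC)c(OC)c1OCOC | intermediate
10 | 2,4,6-trimethoxyphenol | COc1cc(OC)c(O)c(OC)c1 | starting material
11 | ring A–C trimer methoxymethyl ether | COc1cc(OC)c(c(OC)c1)Oc1cc(OC)c(c(OC)c1)Oc1cc(OC)c(OC)c(OC)c1OCOC | intermediate
12 | ring A–C trimer phenol | COc1cc(OC)c(c(OC)c1)Oc1cc(OC)c(c(OC)c1)Oc1cc(OC)c(OC)c(OC)c1O | intermediate
13 | ring A–E pentamer methoxymethyl ether | COc1cc(OC)c(c(OC)c1)Oc1cc(OC)c(c(OC)c1)Oc1cc(OC)c(OC)c(OC)c1Oc1cc(OC)c(c(OC)c1)Oc1cc(OC)c(OC)c(OC)c1OCOC | intermediate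
14 | ring A–E pentamer phenol | COc1cc(OC)c(c(OC)c1)Oc1cc(OC)c(c(OC)c1)Oc1cc(OC)c(OC)c(OC)c1Oc1cc(OC)c(c(OC)c1)Oc1cc(OC)c(OC)c(OC)c1O | intermediate
15 | ring A–G heptamer methoxymethyl ether | COc1cc(OC)c(c(OC)c1)Oc1cc(OC)c(c(OC)c1)Oc1cc(OC)c(OC)c(OC)c1Oc1cc(OC)c(c(OC)c1)Oc1cc(OC)c(OC)c(OC)c1Oc1cc(OC)c(c(OC)c1)Oc1cc(OC)c(OC)c(OC)c1OCOC | intermediate
16 | ring A–G heptamer phenol | COc1cc(OC)c(c(OC)c1)Oc1cc(OC)c(c(OC)c1)Oc1cc(OC)c(OC)c(OC)c1Oc1cc(OC)c(c(OC)c1)Oc1cc(OC)c(OC)c(OC)c1Oc1cc(OC)c(c(OC)c1)Oc1cc(OC)c(OC)c(OC)c1O | intermediate
17 | 4-hydroxy-3,5-dimethoxyphenylboronic acid pinacol ester | COc1cc(B2OC(C)(C)C(C)(C)O2)cc(OC)c1O | starting material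
18 | trichloroethylene | ClC=C(Cl)Cl | starting material
19 | 4-[(E)-1,2-dichlorovinyloxy]-3,5-dimethoxyphenylboronic acid pinacol ester | Cl/C=C(/Cl)Oc1c(OC)cc(B2OC(C)(C)C(C)(C)O2)cc1OC | intermediate
20 | [4-[(E)-1,2-dichlorovinyloxy]-3,5-dimethoxyphenyl]boronic acid | Cl/C=C(/Cl)Oc1c(OC)cc(B(O)O)cc1OC | intermediate
21 | ring A–H octamer (E)-1,2-dichlorovinyl ether | COc1cc(OC)c(c(OC)c1)Oc1cc(OC)c(c(OC)c1)Oc1cc(OC)c(OC)c(OC)c1Oc1cc(OC)c(c(OC)c1)Oc1cc(OC)c(OC)c(OC)c1Oc1cc(OC)c(c(OC)c1)Oc1cc(OC)c(OC)c(OC)c1Oc1cc(OC)c(c(OC)c1)O/C(Cl)=C\Cl | intermediate
22 | ring A–H octamer chloroethynyl ether | COc1cc(OC)c(c(OC)c1)Oc1cc(OC)c(c(OC)c1)Oc1cc(OC)c(OC)c(OC)c1Oc1cc(OC)c(c(OC)c1)Oc1cc(OC)c(OC)c(OC)c1Oc1cc(OC)c(c(OC)c1)Oc1cc(OC)c(OC)c(OC)c1Oc1cc(OC)c(c(OC)c1)OC#CCl | intermediate (not isolated)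
23 | ring A–H octamer lithium acetylide | COc1cc(OC)c(c(OC)c1)Oc1cc(OC)c(c(OC)c1)Oc1cc(OC)c(OC)c(OC)c1Oc1cc(OC)c(c(OC)c1)Oc1cc(OC)c(OC)c(OC)c1Oc1cc(OC)c(c(OC)c1)Oc1cc(OC)c(OC)c(OC)c1Oc1cc(OC)c(c(OC)c1)OC#C[Li] | intermediate (not isolated)
24 | ring A–H octamer aryl ethynyl ether | COc1cc(OC)c(c(OC)c1)Oc1cc(OC)c(c(OC)c1)Oc1cc(OC)c(OC)c(OC)c1Oc1cc(OC)c(c(OC)c1)Oc1cc(OC)c(OC)c(OC)c1Oc1cc(OC)c(c(OC)c1)Oc1cc(OC)c(OC)c(OC)c1Oc1cc(OC)c(c(OC)c1)OC#C | intermediate
25 | 1,1,2-trimethoxyethane | COCC(OC)OC | starting material
26 | (Z)-1,2-dimethoxyethene | CO/C=C\OC | intermediate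
27 | chromium hexacarbonyl, Cr(CO)6 | O=C=[Cr](=C=O)(=C=O)(=C=O)(=C=O)=C=O | starting material
28 | (Z)-1,2-dimethoxyvinyllithium | CO/C=C(\OC)[Li] | intermediate (not isolated)
29 | lithium pentacarbonyl[(Z)-2,3-dimethoxyacryloyl]chromate | CO/C=C(\OC)C([O-])=[Cr](=C=O)(=C=O)(=C=O)(=C=O)=C=O.[Li+] | intermediate (not isolated)
30 | pentacarbonyl[(Z)-1,2-dimethoxyvinyl(methoxy)carbene]chromium | CO/C=C(\OC)C(OC)=[Cr](=C=O)(=C=O)(=C=O)(=C=O)=C=O | intermediate
31 | Cr(CO)3 complex of 32, bound eta-6 through ring I (written as arene and Cr(CO)3 fragment) | COc1cc(OC)c(c(OC)c1)Oc1cc(OC)c(c(OC)c1)Oc1cc(OC)c(OC)c(OC)c1Oc1cc(OC)c(c(OC)c1)Oc1cc(OC)c(OC)c(OC)c1Oc1cc(OC)c(c(OC)c1)Oc1cc(OC)c(OC)c(OC)c1Oc1cc(OC)c(c(OC)c1)Oc1cc(OC)c(OC)c(OC)c1O.O=C=[Cr](=C=O)=C=O | intermediate (not isolated)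
32 | ring A–I nonamer phenol (free OH on C2 of ring I) | COc1cc(OC)c(c(OC)c1)Oc1cc(OC)c(c(OC)c1)Oc1cc(OC)c(OC)c(OC)c1Oc1cc(OC)c(c(OC)c1)Oc1cc(OC)c(OC)c(OC)c1Oc1cc(OC)c(c(OC)c1)Oc1cc(OC)c(OC)c(OC)c1Oc1cc(OC)c(c(OC)c1)Oc1cc(OC)c(OC)c(OC)c1O | intermediate
33 | permethylated ring A–J decamer | COc1cc(OC)c(c(OC)c1)Oc1cc(OC)c(c(OC)c1)Oc1cc(OC)c(OC)c(OC)c1Oc1cc(OC)c(c(OC)c1)Oc1cc(OC)c(OC)c(OC)c1Oc1cc(OC)c(c(OC)c1)Oc1cc(OC)c(OC)c(OC)c1Oc1cc(OC)c(c(OC)c1)Oc1cc(OC)c(OC)c(OC)c1Oc1cc(OC)c(OC)c(OC)c1 | intermediate
34 | CNP0255890.0 (no stereocenter) | Oc1cc(O)c(Oc2cc(O)c(Oc3cc(O)c(O)c(O)c3Oc3cc(O)c(Oc4cc(O)c(O)c(O)c4Oc4cc(O)c(Oc5cc(O)c(O)c(O)c5Oc5cc(O)c(Oc6cc(O)c(O)c(O)c6Oc6cc(O)c(O)c(O)c6)c(O)c5)c(O)c4)c(O)c3)c(O)c2)c(O)c1 | target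

## Step count and least certain steps

Total step count: 19. Longest linear sequence: 15 steps (steps 1–10, 13, 14, 17, 18, 19); steps 11–12 and 15–16 are side branches.

**Step 17 (key step).** Three things are most likely to go wrong. Carbonyl insertion may stall after alkyne insertion because the aryloxy group stabilises the new carbene, which would divert the cascade to non-annulated products. The ynol ether may oligomerise thermally before it inserts. The para-methoxyphenol may be over-oxidised while chromium is being removed. The fallback sets out from 16 and 9: one more Chan–Lam coupling (Cu(OAc)2, pyridine, CH2Cl2, air) gives the ring A–I nonamer methoxymethyl ether F1, and HCl in methanol removes the acetal to come back to the route at 32. It works because the H–I pair is the same repeat as B–C, so the building block already in hand supplies ring I by polar chemistry only.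

**Step 16.** The vinyllithium has its C–Li bond anti to the β-methoxy group, so β-elimination of LiOMe to an alkoxyalkyne may outrun addition to Cr(CO)6. The fallback sets out from 25, whose step 15 elimination also delivers (E)-1,2-dimethoxyethene F2, taken by fractional distillation. t-BuLi gives (E)-1,2-dimethoxyvinyllithium F3, in which lithium is syn to the β-methoxy group, so no leaving group is anti-periplanar and the oxygen can coordinate the metal. Cr(CO)6 then gives the lithium acylchromate F4 and Me3OBF4 the E-configured carbene complex F5. F5 takes the place of 30 in the benzannulation and the route is rejoined at 32, because the vinyl geometry disappears on aromatisation.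

**Step 2.** Metalation may be incomplete or may stray to a ring B position ortho to a single methoxy group, and the oxidation may be incomplete. The fallback sets out from 3 and uses electrophilic substitution instead of deprotonation. Rieche formylation (Cl2CHOMe, TiCl4, CH2Cl2, 0 °C) at the most electron-rich carbon, C2 of ring C (ortho to two oxygens, para to a third), gives 6-(2,6-dimethoxyphenoxy)-2,3,4-trimethoxybenzaldehyde F6. Baeyer–Villiger oxidation (mCPBA, CH2Cl2) gives the aryl formate F7, and K2CO3 in methanol releases the phenol, returning to the route at 6.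

**Step 7 (the same concern applies to steps 5, 9, 13 and 18).** C–O bond formation at the flanked phenol may be slow, so that protodeboronation and oxidative self-coupling use up the boronic acid. The fallback sets out from 9: CuBr2 in aqueous methanol (bromodeboronation) gives 5-bromo-1,3-dimethoxy-2-[3,4,5-trimethoxy-2-(methoxymethoxy)phenoxy]benzene F8. Ullmann coupling of F8 with 12 (CuI, picolinic acid, K3PO4, DMSO, 90 °C) comes back to the route at 13. The same bromide can serve the other iterations.

**Step 19.** Cleavage of twenty-six ethers may stop short, and the polyphenol may be oxidised by air during isolation. The fallback sets out from 33: the crude product of the BBr3 treatment is acetylated (Ac2O, pyridine) to the hexacosaacetate F9, which is stable in air and can be chromatographed away from under-demethylated material. HCl in degassed methanol then removes the acetates and comes back to the route at 34.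

## Further compounds

F1 | step 17 | ring A–I nonamer methoxymethyl ether | COc1cc(OC)c(c(OC)c1)Oc1cc(OC)c(c(OC)c1)Oc1cc(OC)c(OC)c(OC)c1Oc1cc(OC)c(c(OC)c1)Oc1cc(OC)c(OC)c(OC)c1Oc1cc(OC)c(c(OC)c1)Oc1cc(OC)c(OC)c(OC)c1Oc1cc(OC)c(c(OC)c1)Oc1cc(OC)c(OC)c(OC)c1OCOC
F2 | step 16 | (E)-1,2-dimethoxyethene | CO/C=C/OC
F3 | step 16 | (E)-1,2-dimethoxyvinyllithium | CO/C=C(/OC)[Li]
F4 | step 16 | lithium pentacarbonyl[(E)-2,3-dimethoxyacryloyl]chromate | CO/C=C(/OC)C([O-])=[Cr](=C=O)(=C=O)(=C=O)(=C=O)=C=O.[Li+]
F5 | step 16 | pentacarbonyl[(E)-1,2-dimethoxyvinyl(methoxy)carbene]chromium | CO/C=C(/OC)C(OC)=[Cr](=C=O)(=C=O)(=C=O)(=C=O)=C=O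
F6 | step 2 | 6-(2,6-dimethoxyphenoxy)-2,3,4-trimethoxybenzaldehyde | COc1cccc(OC)c1Oc1cc(OC)c(OC)c(OC)c1C=O
F7 | step 2 | 6-(2,6-dimethoxyphenoxy)-2,3,4-trimethoxyphenyl formate | COc1cccc(OC)c1Oc1cc(OC)c(OC)c(OC)c1OC=O
F8 | step 7 | 5-bromo-1,3-dimethoxy-2-[3,4,5-trimethoxy-2-(methoxymethoxy)phenoxy]benzene | COc1cc(Br)cc(OC)c1Oc1cc(OC)c(OC)c(OC)c1OCOC
F9 | step 19 | hexacosaacetate of 34 (every hydroxyl as its acetate) | CC(=O)Oc1cc(OC(C)=O)c(c(OC(C)=O)c1)Oc1cc(OC(C)=O)c(c(OC(C)=O)c1)Oc1cc(OC(C)=O)c(OC(C)=O)c(OC(C)=O)c1Oc1cc(OC(C)=O)c(c(OC(C)=O)c1)Oc1cc(OC(C)=O)c(OC(C)=O)c(OC(C)=O)c1Oc1cc(OC(C)=O)c(c(OC(C)=O)c1)Oc1cc(OC(C)=O)c(OC(C)=O)c(OC(C)=O)c1Oc1cc(OC(C)=O)c(c(OC(C)=O)c1)Oc1cc(OC(C)=O)c(OC(C)=O)c(OC(C)=O)c1Oc1cc(OC(C)=O)c(OC(C)=O)c(OC(C)=O)c1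
A1 | alternative 1 | cyclopentadienyl(eta-6-2,5-dichloro-1,3-dimethoxybenzene)ruthenium hexafluorophosphate, written as separated ions | COc1cc(Cl)cc(OC)c1Cl.[Ru+2].c1cc[cH-]c1.F[P-](F)(F)(F)(F)F
A2 | alternative 1 | 3,4,5-trimethoxy-2-(3,4,5-trimethoxyphenoxy)phenol (ring I–J phenol) | COc1cc(Oc2c(O)cc(OC)c(OC)c2OC)cc(OC)c1OC
A3 | alternative 1 | permethylated decamer bound eta-6 through ring H to cyclopentadienylruthenium hexafluorophosphate, written as separated ions | COc1cc(OC)c(c(OC)c1)Oc1cc(OC)c(c(OC)c1)Oc1cc(OC)c(OC)c(OC)c1Oc1cc(OC)c(c(OC)c1)Oc1cc(OC)c(OC)c(OC)c1Oc1cc(OC)c(c(OC)c1)Oc1cc(OC)c(OC)c(OC)c1Oc1cc(OC)c(c(OC)c1)Oc1cc(OC)c(OC)c(OC)c1Oc1cc(OC)c(OC)c(OC)c1.[Ru+2].c1cc[cH-]c1.F[P-](F)(F)(F)(F)F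
A4 | alternative 2 | dimethyl 3-oxopentanedioate | COC(=O)CC(=O)CC(=O)OC
A5 | alternative 2 | dimethyl 2-(aryloxy)malonate carrying the permethylated ring B–J nonamer | COC(=O)C(C(=O)OC)Oc1cc(OC)c(c(OC)c1)Oc1cc(OC)c(OC)c(OC)c1Oc1cc(OC)c(c(OC)c1)Oc1cc(OC)c(OC)c(OC)c1Oc1cc(OC)c(c(OC)c1)Oc1cc(OC)c(OC)c(OC)c1Oc1cc(OC)c(c(OC)c1)Oc1cc(OC)c(OC)c(OC)c1Oc1cc(OC)c(OC)c(OC)c1
A6 | alternative 2 | decamer with ring A as dimethyl 5-aryloxy-2,4,6-trihydroxyisophthalate | COC(=O)c2c(O)c(Oc1cc(OC)c(c(OC)c1)Oc1cc(OC)c(OC)c(OC)c1Oc1cc(OC)c(c(OC)c1)Oc1cc(OC)c(OC)c(OC)c1Oc1cc(OC)c(c(OC)c1)Oc1cc(OC)c(OC)c(OC)c1Oc1cc(OC)c(c(OC)c1)Oc1cc(OC)c(OC)c(OC)c1Oc1cc(OC)c(OC)c(OC)c1)c(O)c(C(=O)OC)c2O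
A7 | alternative 3 | 4-hydroxy-2,3-dimethoxy-4-[1-(aryloxy)vinyl]cyclobut-2-en-1-one carrying rings A and B (racemic at C4) | COc1cc(OC)c(c(OC)c1)Oc1cc(OC)c(c(OC)c1)OC(=C)C1(O)C(OC)=C(OC)C1=O
A8 | alternative 3 | ring A–C trimer with free hydroxyls on C2 and C5 of ring C | COc1cc(OC)c(c(OC)c1)Oc1cc(OC)c(c(OC)c1)Oc1cc(O)c(OC)c(OC)c1O
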